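The reading asked for falls at 4.0 d, well past the last amber reading at 15.0 h, so the amber flask is reckoned from the green run, which reached that time.

| setting | amber | green | flask |
|---|---|---|---|
| solid substrate | 12 mM | 18 mM | 12 mM |
| gas phase | 1 mM (held) | 1 mM (held) | 1.0 mM (held) |
| remark | the very flask that is asked about, followed so far | run made earlier |  |
| time |  |  | 4.0 d |

amber run (percent of the solid substrate charged)

| time / h | target / % | solid substrate / % |
|---|---|---|
| 4.00 | 0.9 | 97.3 |
| 8.00 | 1.6 | 92.5 |
| 12.0 | 4.8 | 88.0 |
| 15.0 | 4.0 | 85.1 |

green run (percent of the solid substrate charged)

| time / d | target / % | solid substrate / % |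
|---|---|---|
| 1.04 | 4.4 | 82.9 |
| 2.08 | 6.9 | 66.5 |
| 3.00 | 10.2 | 52.9 |
| 4.00 | 10.3 | 39.1 |

(scatter of a reading: 1 percentage point)

- solid substrate is a solid; its amount is given per volume of the solution
- the analysis behind the earlier runs scatters by 1 percentage point, standard deviation
- at the start none of the solid substrate is in solution
- at the start none of the gas phase is in solution

1. amount of target at 4.0 d, in percent of the solid substrate charged
2. concentration of dissolved gas in solution at 4.0 d, in percent of saturation

The ledger is kept in mM of solid substrate, the limiting reagent, as the gas phase is held. The green flask lost 11.0 mM by 4.00 d, on average 0.114 mM h⁻¹. The amber flask lost 0.119 mM h⁻¹ up to 15.0 h, nearly the same from a smaller charge. Dividing the gain of target by the loss of solid drops time out: the green flask stood at 0.169 mol of target per mol of solid substrate lost, and this reading is the ledger yield.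

The reckoning made here books the amber flask at 4.0 d thus: 11.0 mM lost of 12 mM, leaving c(solid substrate) at 1.04 mM. Of the loss, c(target) takes 1.85 mM, which is 15.4% of the charge, and 9.11 mM goes to species unread, which closes the books.

The forecast, reasoning from “a supply limit, probably gas transfer”, gives 15% of target, slightly below this reckoning, on 9 mM of solid substrate consumed against 11.0 mM here, and 57% of saturation, for which the ledger has no entry.

The simulation gives 16.1% of target and 64.4% of saturation, the latter 7.4 percentage points above the forecast.

    starting material → side product (k = 0.00447 min⁻¹)
    starting material + dissolved gas → target (k = 5.26 L mol⁻¹ min⁻¹)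
    dissolved gas + target → over-reaction product (k = 0.576 L mol⁻¹ min⁻¹)
    solid substrate ⇌ starting material, rate k4*(cs4 - [starting material]) while solid is left; crystals form when [starting material] > cs4 (solubility = 6.70 mM, k = 2.94 × 10⁻⁴ min⁻¹)
    gas phase ⇌ dissolved gas, rate k5*(csat - [dissolved gas]) (kL = 0.00430 min⁻¹)

In the amber flask, solid substrate fell from 54.3% at 2.00 d to 8.73% at 4.00 d, while starting material held near 2.01% and dissolved gas went from 0.679 mM to 0.644 mM. Over that stretch side product reached 49.7% and over-reaction product 23.4%. The ledger yield on the solid lost gives 15.4% against 16.1%.

The same flask read at 2.50 d holds 42.9% of solid substrate, so the ledger yield gives 9.66% of target. The computed value is higher, at 13.4%.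

The numbers in the tables were computed with constants of no real substance; scatter was added.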